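**Plan**

- Retrosynthesis: the C3 acetate, C15 acid and C19 alcohol go back to a protected Δ7-labdene, and the C7=C8 alkene to a C7 ketone. Ring B is then cut at C9–C10 and C5=C6. C10 (quaternary, methyl) and C9 (side chain) are vicinal and cis on ring B, and C5–C6–C7 can be an enone made from a methyl ketone, so ring B is a Robinson retron with the chain on the vinyl ketone.
- The fragments are ring A ketone 7 (from 2-methylcyclohexane-1,3-dione and formaldehyde) and enone 13 (C11–C16 from (R)-citronellol).
- Forward: ring A is made first; the chain-bearing enone is joined and ring B closed in one annulation. Then follow C17 by α′-methylation, Li/NH3 reduction, enol triflate reduction to Δ7, and ring A/side-chain adjustment.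
- Stereochemistry: C13 comes from (R)-citronellol; C4 (and a temporary, epimeric C3) from enzymatic desymmetrisation; C10 and C9 from the annulation under control of C4/C3; C5 from dissolving-metal reduction; C3 finally from equatorial hydride delivery to the C3 ketone.

Key step: step 9

Assumption: labdane-type numbering is used throughout (ring A C1–C5/C10, ring B C5–C10, chain C11–C16, C17 on C8, C19 = CH2O carbon on C4, C20 on C10), and a ketoreductase with the (2R,3R) preference needed in step 3 is taken to be found by screening an enzyme panel.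

**Route**

Step 1
Reactants: 1 2-methylcyclohexane-1,3-dione; 2 formaldehyde (37% aqueous)
Product: 3 2-(hydroxymethyl)-2-methylcyclohexane-1,3-dione
Conditions: 37% aq. HCHO, NaHCO3 (cat.), H2O, 20 °C
Reagents that add atoms: none
Why: Tollens-type aldol hydroxymethylation at C2 of the enolised 1,3-dione installs the future C19 on the future C4; with no second α-hydrogen at that carbon, no Knoevenagel dehydration can follow.

Step 2
Reactants: 3 2-(hydroxymethyl)-2-methylcyclohexane-1,3-dione
Product: 4 2-[(methoxymethoxy)methyl]-2-methylcyclohexane-1,3-dione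
Conditions: CH2(OMe)2 (solvent), LiBr, TsOH·H2O (cat.), 20 °C
Reagents that add atoms: dimethoxymethane, COCOC
Why: acid-catalysed transacetalisation (MOM ether formation) protects the neopentyl alcohol without base, which would cause retro-aldol loss of formaldehyde; MOM survives Li/NH3 and is orthogonal to the silyl ethers used later.

Step 3
Reactants: 4 2-[(methoxymethoxy)methyl]-2-methylcyclohexane-1,3-dione
Product: 5 (2R,3R)-3-hydroxy-2-[(methoxymethoxy)methyl]-2-methylcyclohexan-1-one
Conditions: ketoreductase (panel-selected), NADP+ (cat.), i-PrOH, pH 7 phosphate buffer, 30 °C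
Reagents that add atoms: none
Why: enzymatic desymmetrising carbonyl reduction of a prochiral 2,2-disubstituted cyclic 1,3-dione (the reaction class of yeast and ketoreductase reductions of 2-alkyl-2-methylcyclohexane-1,3-diones); the enzyme selects one enantiotopic carbonyl and one face, so C4 and the temporary C3 carbinol (OH cis to CH2OMOM) are set together.

Step 4
Reactants: 5 (2R,3R)-3-hydroxy-2-[(methoxymethoxy)methyl]-2-methylcyclohexan-1-one
Product: 6 (2R,3R)-3-(tert-butyldimethylsilyloxy)-2-[(methoxymethoxy)methyl]-2-methylcyclohexan-1-one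
Conditions: TBSCl, imidazole, DMF, 40 °C
Reagents that add atoms: tert-butyldimethylsilyl chloride, CC(C)(C)[Si](C)(C)Cl
Why: imidazole-mediated silylation of the hindered secondary alcohol blocks retro-aldol opening and supplies the equatorial C3 group used for conformational control in step 9.

Step 5
Reactants: 6 (2R,3R)-3-(tert-butyldimethylsilyloxy)-2-[(methoxymethoxy)methyl]-2-methylcyclohexan-1-one
Product: 7 ring A ketone (2R,3R)-3-(tert-butyldimethylsilyloxy)-2-[(methoxymethoxy)methyl]-2,6-dimethylcyclohexan-1-one (C6 epimers)
Conditions: LDA, THF, −78 °C; MeI, −78 → 0 °C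
Reagents that add atoms: iodomethane, CI
Why: kinetic enolate alkylation; the ring C6 (labdane C10) is the only enolisable position because C2 is quaternary, and its configuration is irrelevant since it is enolised again in step 9.

Step 6
Reactants: 8 (R)-citronellol
Product: 9 (R)-citronellyl triisopropylsilyl ether
Conditions: TIPSCl, imidazole, DMF, 20 °C
Reagents that add atoms: triisopropylsilyl chloride, CC(C)[Si](Cl)(C(C)C)C(C)C
Why: standard silyl protection of the primary alcohol (future C15) with a group stable to base, LDA and Li/NH3; the C13 stereocentre is untouched.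

Step 7
Reactants: 9 (R)-citronellyl triisopropylsilyl ether
Product: 11 (4R)-4-methyl-6-(triisopropylsilyloxy)hexanal, via ozonide 10 (not isolated)
Conditions: O3, CH2Cl2, −78 °C; then PPh3, −78 → 20 °C
Reagents that add atoms: ozone, [O-][O+]=O
Why: ozonolysis with reductive work-up (Criegee mechanism) cleaves the trisubstituted alkene to the aldehyde without touching the remote stereocentre.

Step 8
Reactants: 11 (4R)-4-methyl-6-(triisopropylsilyloxy)hexanal; 12 1-(triphenylphosphoranylidene)propan-2-one
Product: 13 (3E,7R)-7-methyl-9-(triisopropylsilyloxy)non-3-en-2-one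
Conditions: toluene, 90 °C
Reagents that add atoms: none
Why: Wittig olefination with a stabilised acyl ylide should give the (E)-enone selectively.

Step 9
Reactants: 7 ring A ketone; 13 (3E,7R)-7-methyl-9-(triisopropylsilyloxy)non-3-en-2-one
Product: 16 annulation enone (3-O-TBS-19-O-MOM-15-O-TIPS-17-norlabd-5-en-7-one), via Michael adduct 1,5-diketone 14 (not isolated), via ketol 15 (not isolated)
Conditions: NaH, 1,4-dioxane, 60 °C; 13, 20 °C; then KOH, MeOH, 60 °C (one pot)
Reagents that add atoms: none
Why: Robinson annulation: the sodium enolate of 7, which can form only toward C10 because C4 is quaternary, adds through C10 to C9 of the (E)-enone to give diketone 14, whose methyl ketone enolises at C6 and attacks the C5 carbonyl (ketol 15) before E1cB dehydration gives the C5=C6 enone. The closest known reaction type is the annulation of 2-methylcyclohexanones with (E)-β-alkyl vinyl ketones, which gives cis-4,4a-dialkyl octalones in eremophilane syntheses. Ring B closes by a 6-(enolexo)-exo-trig aldol; closure through C8 would give a cyclobutane and does not compete. C10 is set by approach of the enone to the enolate face anti to the pseudoaxial C4 CH2OMOM group, since the half-chair with the C3 silyloxy group equatorial (the reason for the C3 epimer) places this larger C4 substituent axial; C9 therefore enters cis to the C4 methyl and the C10 methyl ends syn to C19. C9 is set relative to C10 by the sodium-bridged synclinal Michael transition state favoured in dioxane, which puts the C9 chain cis to the C10 methyl on ring B. The step needs C- over O-attack and 1,4- over 1,2-addition, secured by the soft, fully substituted enolate and reversible aldolisation, and it needs the hindered aldol onto C5 to go to completion, for which the methanolic KOH stage is included.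

Step 10
Reactants: 16 annulation enone
Product: 17 8-methyl enone (3-O-TBS-19-O-MOM-15-O-TIPS-labd-5-en-7-one, C8 epimers)
Conditions: LDA, THF, −78 °C; MeI, DMPU, −78 → −20 °C
Reagents that add atoms: iodomethane, CI
Why: kinetic α′-deprotonation of the enone gives the cross-conjugated dienolate at C8, the only enolisable carbon because C4 and C10 are quaternary, and alkylation installs C17; the C8 configuration does not matter because C8 becomes sp2 in step 12.

Step 11
Reactants: 17 8-methyl enone
Product: 18 trans-decalone (3-O-TBS-19-O-MOM-15-O-TIPS-labdan-7-one, H5 trans to C20, C8 epimers)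
Conditions: Li, NH3(l)/THF, t-BuOH (1 equiv), −78 °C; then NH4Cl
Reagents that add atoms: none
Why: dissolving-metal (Birch-type) enone reduction; protonation of the C5 carbanion anti to the angular C10 methyl should give the trans ring fusion and so set C5, while silyl ethers and the MOM ether are inert.

Step 12
Reactants: 18 trans-decalone
Product: 19 Δ7 enol triflate (3-O-TBS-19-O-MOM-15-O-TIPS-labd-7-en-7-yl trifluoromethanesulfonate)
Conditions: Tf2O, 2,6-di-tert-butyl-4-methylpyridine, CH2Cl2, 0 → 20 °C
Reagents that add atoms: trifluoromethanesulfonic anhydride, O=S(=O)(OS(=O)(=O)C(F)(F)F)C(F)(F)F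
Why: enol triflate formation under equilibrating (thermodynamic) conditions with a hindered pyridine base should favour the more substituted C7=C8 enol over C6=C7, fixing the alkene position and removing the C8 stereocentre.

Step 13
Reactants: 19 Δ7 enol triflate
Product: 20 Δ7-labdene tris-ether (3-O-TBS-19-O-MOM-15-O-TIPS-labd-7-ene-3,15,19-triol)
Conditions: Pd(OAc)2 (cat.), PPh3 (cat.), HCO2H, n-Bu3N, DMF, 60 °C
Reagents that add atoms: none
Why: palladium-catalysed formate reduction of a vinyl triflate (oxidative addition, formate exchange, decarboxylation, reductive elimination) replaces OTf by H without moving the double bond.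

Step 14
Reactants: 20 Δ7-labdene tris-ether
Product: 21 diol (19-O-MOM-labd-7-ene-3,15,19-triol, 3-OH equatorial)
Conditions: HF·pyridine, pyridine/THF, 0 → 40 °C
Reagents that add atoms: none
Why: fluoride-mediated desilylation removes both silyl ethers in one operation while the MOM acetal and the trisubstituted alkene are stable.

Step 15
Reactants: 21 diol
Product: 22 keto aldehyde (19-(methoxymethoxy)-3-oxolabd-7-en-15-al)
Conditions: Dess–Martin periodinane, CH2Cl2, 20 °C
Reagents that add atoms: none
Why: Dess–Martin oxidation converts the C3 carbinol to the ketone (erasing the temporary C3 configuration) and the C15 alcohol to the aldehyde; C13 is β to the new carbonyl and cannot epimerise.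

Step 16
Reactants: 22 keto aldehyde
Product: 23 keto acid (19-(methoxymethoxy)-3-oxolabd-7-en-15-oic acid)
Conditions: NaClO2, NaH2PO4, 2-methyl-2-butene, t-BuOH/H2O, 20 °C
Reagents that add atoms: sodium chlorite, [Na+].[O-]Cl=O
Why: Pinnick oxidation takes the aldehyde to the acid chemoselectively; the scavenger protects the ring alkene from hypochlorous acid.

Step 17
Reactants: 23 keto acid
Product: 24 axial hydroxy acid (3-hydroxy-19-(methoxymethoxy)labd-7-en-15-oic acid, 3-OH axial and trans to C19)
Conditions: L-Selectride (3 equiv), THF, −78 °C; aq. HCl work-up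
Reagents that add atoms: none
Why: bulky trialkylborohydride reduction of a cyclohexanone by equatorial attack should give the axial C3 alcohol (as in reductions of 4,4-disubstituted 3-oxo terpenoids), setting C3; the carboxylate formed by the first equivalent is not reduced.

Step 18
Reactants: 24 axial hydroxy acid
Product: 26 acetoxy acid (3-acetoxy-19-(methoxymethoxy)labd-7-en-15-oic acid), via mixed anhydride 25 (not isolated)
Conditions: Ac2O, pyridine, DMAP (cat.), 40 °C; then aq. NaHCO3/THF, then acidify
Reagents that add atoms: acetic anhydride, CC(=O)OC(C)=O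
Why: DMAP-catalysed acylation esterifies the hindered axial alcohol; the carboxyl group is acetylated as well and is returned by hydrolysis of the mixed anhydride at its acetyl carbonyl during work-up.

Step 19
Reactants: 26 acetoxy acid
Product: 27 (3S,4R,5S,9R,10S,13R)-3-acetoxy-19-hydroxylabd-7-en-15-oic acid
Conditions: ZnBr2, n-PrSH, CH2Cl2, 0 °C
Reagents that add atoms: none
Why: Lewis acid–thiol transacetalisation cleaves the MOM ether under non-protic conditions that leave the acetate, acid and alkene intact; acyl migration is not expected because O3 and C19 are trans-diaxial.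

**Compound list**

1 | 2-methylcyclohexane-1,3-dione | CC1C(=O)CCCC1=O | starting material
2 | formaldehyde (37% aqueous) | C=O | starting material
3 | 2-(hydroxymethyl)-2-methylcyclohexane-1,3-dione | CC1(CO)C(=O)CCCC1=O | intermediate
4 | 2-[(methoxymethoxy)methyl]-2-methylcyclohexane-1,3-dione | COCOCC1(C)C(=O)CCCC1=O | intermediate
5 | (2R,3R)-3-hydroxy-2-[(methoxymethoxy)methyl]-2-methylcyclohexan-1-one (OH cis to CH2OMOM) | O[C@@H]1CCCC(=O)[C@]1(C)COCOC | intermediate
6 | (2R,3R)-3-(tert-butyldimethylsilyloxy)-2-[(methoxymethoxy)methyl]-2-methylcyclohexan-1-one | CC(C)(C)[Si](C)(C)O[C@@H]1CCCC(=O)[C@]1(C)COCOC | intermediate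
7 | ring A ketone, (2R,3R)-3-(tert-butyldimethylsilyloxy)-2-[(methoxymethoxy)methyl]-2,6-dimethylcyclohexan-1-one, C6 epimers | CC(C)(C)[Si](C)(C)O[C@@H]1CCC(C)C(=O)[C@]1(C)COCOC | intermediate
8 | (R)-citronellol | CC(C)=CCC[C@@H](C)CCO | starting material
9 | (R)-citronellyl triisopropylsilyl ether | CC(C)=CCC[C@@H](C)CCO[Si](C(C)C)(C(C)C)C(C)C | intermediate
10 | ozonide, 3,3-dimethyl-5-[(3R)-3-methyl-5-(triisopropylsilyloxy)pentyl]-1,2,4-trioxolane | CC1(C)OOC(CC[C@@H](C)CCO[Si](C(C)C)(C(C)C)C(C)C)O1 | intermediate
11 | (4R)-4-methyl-6-(triisopropylsilyloxy)hexanal | O=CCC[C@@H](C)CCO[Si](C(C)C)(C(C)C)C(C)C | intermediate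
12 | 1-(triphenylphosphoranylidene)propan-2-one | CC(=O)C=P(c1ccccc1)(c1ccccc1)c1ccccc1 | starting material
13 | (3E,7R)-7-methyl-9-(triisopropylsilyloxy)non-3-en-2-one | CC(=O)/C=C/CC[C@@H](C)CCO[Si](C(C)C)(C(C)C)C(C)C | intermediate
14 | Michael adduct 1,5-diketone: ring A ketone with C10 bearing methyl and the C9 carbon (C9 carries CH2COCH3 and the C11–C15 chain); C4, C9, C10, C13 as in 27 | CC(C)(C)[Si](C)(C)O[C@@H]1CC[C@@](C)([C@@H](CC(C)=O)CC[C@@H](C)CCO[Si](C(C)C)(C(C)C)C(C)C)C(=O)[C@]1(C)COCOC | intermediate
15 | ketol: 5-hydroxy-17-norlabdan-7-one tris-ether, C5 configuration open | CC(C)(C)[Si](C)(C)O[C@@H]1CC[C@]2(C)C(O)(CC(=O)C[C@H]2CC[C@@H](C)CCO[Si](C(C)C)(C(C)C)C(C)C)[C@]1(C)COCOC | intermediate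
16 | annulation enone: 17-norlabd-5-en-7-one with 3-OTBS, 19-OMOM, 15-OTIPS; OTBS, CH2OMOM, C20 methyl and C9 chain on one face; C13 R | CC(C)(C)[Si](C)(C)O[C@@H]1CC[C@]2(C)C(=CC(=O)C[C@H]2CC[C@@H](C)CCO[Si](C(C)C)(C(C)C)C(C)C)[C@]1(C)COCOC | intermediate
17 | 8-methyl enone: labd-5-en-7-one with 3-OTBS, 19-OMOM, 15-OTIPS, C8 epimers | CC(C)(C)[Si](C)(C)O[C@@H]1CC[C@]2(C)C(=CC(=O)C(C)[C@H]2CC[C@@H](C)CCO[Si](C(C)C)(C(C)C)C(C)C)[C@]1(C)COCOC | intermediate
18 | trans-decalone: labdan-7-one with 3-OTBS, 19-OMOM, 15-OTIPS; H5 trans to C20 methyl; C8 epimers | CC(C)(C)[Si](C)(C)O[C@@H]1CC[C@]2(C)[C@H](CC(=O)C(C)[C@H]2CC[C@@H](C)CCO[Si](C(C)C)(C(C)C)C(C)C)[C@]1(C)COCOC | intermediate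
19 | Δ7 enol triflate: labd-7-en-7-yl triflate with 3-OTBS, 19-OMOM, 15-OTIPS | CC(C)(C)[Si](C)(C)O[C@@H]1CC[C@]2(C)[C@H](CC(OS(=O)(=O)C(F)(F)F)=C(C)[C@H]2CC[C@@H](C)CCO[Si](C(C)C)(C(C)C)C(C)C)[C@]1(C)COCOC | intermediate
20 | Δ7-labdene tris-ether: labd-7-ene with 3-OTBS (equatorial), 19-OMOM, 15-OTIPS | CC(C)(C)[Si](C)(C)O[C@@H]1CC[C@]2(C)[C@H](CC=C(C)[C@H]2CC[C@@H](C)CCO[Si](C(C)C)(C(C)C)C(C)C)[C@]1(C)COCOC | intermediate
21 | diol: 19-(methoxymethoxy)labd-7-ene-3,15-diol, 3-OH equatorial (cis to C19) | O[C@@H]1CC[C@]2(C)[C@H](CC=C(C)[C@H]2CC[C@@H](C)CCO)[C@]1(C)COCOC | intermediate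
22 | keto aldehyde: 19-(methoxymethoxy)-3-oxolabd-7-en-15-al | O=C1CC[C@]2(C)[C@H](CC=C(C)[C@H]2CC[C@@H](C)CC=O)[C@]1(C)COCOC | intermediate
23 | keto acid: 19-(methoxymethoxy)-3-oxolabd-7-en-15-oic acid | O=C1CC[C@]2(C)[C@H](CC=C(C)[C@H]2CC[C@@H](C)CC(=O)O)[C@]1(C)COCOC | intermediate
24 | axial hydroxy acid: (3S)-3-hydroxy-19-(methoxymethoxy)labd-7-en-15-oic acid, 3-OH axial, trans to C19 | O[C@H]1CC[C@]2(C)[C@H](CC=C(C)[C@H]2CC[C@@H](C)CC(=O)O)[C@]1(C)COCOC | intermediate
25 | mixed anhydride: acetic anhydride of 3-acetoxy-19-(methoxymethoxy)labd-7-en-15-oic acid | CC(=O)O[C@H]1CC[C@]2(C)[C@H](CC=C(C)[C@H]2CC[C@@H](C)CC(=O)OC(C)=O)[C@]1(C)COCOC | intermediate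
26 | acetoxy acid: 3-acetoxy-19-(methoxymethoxy)labd-7-en-15-oic acid | CC(=O)O[C@H]1CC[C@]2(C)[C@H](CC=C(C)[C@H]2CC[C@@H](C)CC(=O)O)[C@]1(C)COCOC | intermediate
27 | (3S,4R,5S,9R,10S,13R)-3-acetoxy-19-hydroxylabd-7-en-15-oic acid (CNP0138726.1) | CC(=O)O[C@H]1CC[C@]2(C)[C@H](CC=C(C)[C@H]2CC[C@@H](C)CC(=O)O)[C@]1(C)CO | target

**Step count and risks**

Total steps: 19. Longest linear sequence: 16 (steps 1–5, 9–19); the enone branch is steps 6–8.

Steps most likely to fail:

Step 9. Proton transfer from the enone (α′ and γ hydrogens) to the hindered enolate, or enone self-condensation, may outrun conjugate addition. The aldol closure onto the C5 carbonyl, flanked by two quaternary carbons, may stall at the diketone. Facial selectivity at C10 may be eroded if the half-chair with the C4 methyl axial competes. The fallback separates the two bond formations and uses Lewis acid activation. From 7, LDA and TMSCl should give the trimethylsilyl enol ether of 7 F1. A Mukaiyama–Michael addition of this enol ether to 13 (TiCl4, CH2Cl2, −78 °C), where no basic enolate is present to be quenched, should give diketone 14, now isolated. A separate aldol cyclodehydration of 14 (KOt-Bu, t-BuOH, or pyrrolidine/AcOH with heating) can then be forced independently and returns to 16.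

Step 12. Enolisation of the C7 ketone may not discriminate well enough between C8 and C6, giving a mixture of Δ7 and Δ6 triflates, and the acetal may suffer under prolonged exposure to the anhydride. The fallback fixes regiochemistry before triflation. From 18, equilibrating silylation (TMSCl, Et3N, DMF, 110 °C) should favour the more substituted Δ7 trimethylsilyl enol ether of 18 F2. It is separated from its Δ6 isomer, which can be hydrolysed back to 18 and recycled. Cleavage of the enol ether with MeLi to the regiodefined lithium enolate and trapping with PhNTf2 returns to 19.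

Step 3. The enzyme panel may not contain a catalyst that reduces the required enantiotopic carbonyl from the required face with useful selectivity, or over-reduction to the diol may intervene. The fallback replaces enzyme recognition by reagent control. From 4, a Corey–Bakshi–Shibata desymmetrising reduction (2-methyl-CBS-oxazaborolidine of the matched handedness, catecholborane, toluene, −60 °C) should give 5 directly, with diastereomer separation if needed. This fallback makes no new compound (F0).

Further compounds
F1 | step 9 | trimethylsilyl enol ether of 7, (3R,4R)-4-(tert-butyldimethylsilyloxy)-3-[(methoxymethoxy)methyl]-1,3-dimethyl-2-(trimethylsilyloxy)cyclohex-1-ene | CC(C)(C)[Si](C)(C)O[C@@H]1CCC(C)=C(O[Si](C)(C)C)[C@]1(C)COCOC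
F2 | step 12 | Δ7 trimethylsilyl enol ether of 18, 7-(trimethylsilyloxy)labd-7-ene with 3-OTBS, 19-OMOM, 15-OTIPS | CC(C)(C)[Si](C)(C)O[C@@H]1CC[C@]2(C)[C@H](CC(O[Si](C)(C)C)=C(C)[C@H]2CC[C@@H](C)CCO[Si](C(C)C)(C(C)C)C(C)C)[C@]1(C)COCOC
F0 | step 3 | none | none
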